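Retrosynthetic overview
Target 25 <= twofold angeloylation of diol 23 <= epoxy ketone 22 <= hydroxyl-directed epoxidation, then oxidation, of cyclohexenol 20; the oxirane of the 7-oxabicyclo[4.1.0]heptan-2-one core is carried as the C-6=C-1 alkene and the C-2 ketone as an allylic alcohol.
Key disconnection: ring bond C-4–C-5 (CH bearing the dienyl chain to ring CH2). Enabling feature: with the oxirane read as an alkene, C-5 is allylic to C-6=C-1 and C-4 is allylic to the exocyclic methylene of the side chain, so the bond is the centre of a 1,5-diene. It is the bond the presumed biosynthesis makes when a Z-allylic farnesyl-type cation closes to the bisabolyl cation. The C-2 oxygen, next to the methyl-bearing C-1, is tied to C-5 as a 2,5-dihydrofuran (Z-lock, leaving group and later ketone oxygen), and a CH2SiMe3 group on the side-chain alkene fixes where the exocyclic methylene forms.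
Dihydrofuran 18 <= butenolide 16 <= vinylogous Mukaiyama aldol of silyloxyfuran 13 with enal 11 (sets the C-2 and C-3 carbinol centres).
Enal 11 <= allylsilane ester 9 <= enol triflate of a β-keto ester <= methyl (S)-glycidate 1 (side-chain carbinol centre from the chiral pool).
Ring order: butenolide (step 9), 2,5-dihydrofuran (step 12, temporary), cyclohexene by opening of that ring (step 13), oxirane (step 14).
Key step: step 13

Remarks before the steps
- Core positions follow the target named as a 7-oxabicyclo[4.1.0]heptan-2-one: C-1 (oxirane carbon with methyl), C-2 (C=O), C-3 (CH–O-acyl), C-4 (CH with the dienyl chain), C-5 (CH2), C-6 (oxirane CH). TBS = tert-butyldimethylsilyl; TBSO = tert-butyldimethylsilyloxy; BINOL = 1,1'-bi-2-naphthol.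
- Assumption (step 9): (R)-BINOL is written on the premise that it steers the furan to the aldehyde face giving the (1'S) carbinol; if the sense is the reverse, (S)-BINOL is used and nothing else changes.
- The target is taken as drawn: (1S,3S,4S,6S) core, (3S) side-chain carbinol, both esters (Z) (angelates).

Step 1
Reactants: 1 methyl (2S)-oxirane-2-carboxylate; 2 2-methylprop-1-enylmagnesium bromide
Product: 3 methyl (2S)-2-hydroxy-5-methylhex-4-enoate
Conditions: CuI (10 mol %), THF, −40 → −20 °C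
Reagents that add atoms: 2-methylprop-1-enylmagnesium bromide (2), CC(C)=C[Mg]Br
Why: Copper-catalysed Grignard opening of the glycidic ester at its CH2 carbon (SN2 epoxide opening) should install the prenyl-type terminus without touching the existing stereocentre.

Step 2
Reactants: 3 methyl (2S)-2-hydroxy-5-methylhex-4-enoate
Product: 4 methyl (2S)-2-(TBSO)-5-methylhex-4-enoate
Conditions: TBSCl, imidazole, DMF, rt
Reagents that add atoms: tert-butyldimethylsilyl chloride, CC(C)(C)[Si](C)(C)Cl
Why: Standard silylation of a secondary alcohol, needed to carry this carbinol through the enolate, hydride and Lewis acid steps.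

Step 3
Reactants: 4 methyl (2S)-2-(TBSO)-5-methylhex-4-enoate; 5 tert-butyl acetate
Product: 6 tert-butyl (4S)-4-(TBSO)-7-methyl-3-oxooct-6-enoate
Conditions: LiN(i-Pr)2 (2.2 equiv), 5 (2.2 equiv), THF, −78 °C; then 4, −78 → −20 °C
Reagents that add atoms: tert-butyl acetate (5), CC(=O)OC(C)(C)C
Why: Crossed Claisen condensation of the lithium enolate of tert-butyl acetate with the methyl ester; the product sits as its enolate, which should shield the α-silyloxy stereocentre from epimerisation.

Step 4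
Reactants: 6 tert-butyl (4S)-4-(TBSO)-7-methyl-3-oxooct-6-enoate
Product: 7 tert-butyl (2Z,4S)-4-(TBSO)-7-methyl-3-(trifluoromethylsulfonyloxy)octa-2,6-dienoate
Conditions: NaH, PhNTf2, THF, 0 °C → rt
Reagents that add atoms: N-phenylbis(trifluoromethanesulfonimide), O=S(=O)(N(c1ccccc1)S(=O)(=O)C(F)(F)F)C(F)(F)F
Why: Enol triflate formation by O-sulfonylation of the chelated sodium enolate of the β-keto ester should give the Z isomer (triflate cis to the ester).

Step 5
Reactants: 7 tert-butyl (2Z,4S)-4-(TBSO)-7-methyl-3-(trifluoromethylsulfonyloxy)octa-2,6-dienoate; 8 (trimethylsilyl)methylmagnesium chloride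
Product: 9 tert-butyl (2Z,4S)-4-(TBSO)-7-methyl-3-(trimethylsilylmethyl)octa-2,6-dienoate
Conditions: Pd(PPh3)4 (5 mol %), THF, 0 °C → rt
Reagents that add atoms: (trimethylsilyl)methylmagnesium chloride (8), C[Si](C)(C)C[Mg]Cl
Why: Kumada coupling of an enol triflate with Me3SiCH2MgCl is a standard route to 2-substituted allylsilanes, goes with retention of alkene geometry, and the tert-butyl ester should resist the Grignard reagent.

Step 6
Reactants: 9 tert-butyl (2Z,4S)-4-(TBSO)-7-methyl-3-(trimethylsilylmethyl)octa-2,6-dienoate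
Product: 10 (2Z,4S)-4-(TBSO)-7-methyl-3-(trimethylsilylmethyl)octa-2,6-dien-1-ol
Conditions: i-Bu2AlH (2.5 equiv), CH2Cl2, −78 → −20 °C; neutral aqueous work-up
Reagents that add atoms: none
Why: 1,2-Reduction of the enoate with i-Bu2AlH gives the allylic alcohol, and the neutral work-up avoids acid-induced 1,4-elimination of the γ-silyl allylic alcohol.

Step 7
Reactants: 10 (2Z,4S)-4-(TBSO)-7-methyl-3-(trimethylsilylmethyl)octa-2,6-dien-1-ol
Product: 11 (2Z,4S)-4-(TBSO)-7-methyl-3-(trimethylsilylmethyl)octa-2,6-dienal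
Conditions: MnO2 (activated, excess), CH2Cl2, rt
Reagents that add atoms: none
Why: Allylic oxidation with MnO2 under neutral conditions should give the enal, which is used at once because the cis γ-silyl enal can undergo a thermal silyl shift.

Step 8
Reactants: 12 4-methylfuran-2(5H)-one
Product: 13 4-methyl-2-(trimethylsilyloxy)furan
Conditions: Me3SiOTf, Et3N, Et2O, 0 °C
Reagents that add atoms: trimethylsilyl trifluoromethanesulfonate, C[Si](C)(C)OS(=O)(=O)C(F)(F)F
Why: Soft enolisation and O-silylation of the butenolide (silyl dienol ether formation) gives the aromatic 2-silyloxyfuran.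

Step 9
Reactants: 11 (2Z,4S)-4-(TBSO)-7-methyl-3-(trimethylsilylmethyl)octa-2,6-dienal; 13 4-methyl-2-(trimethylsilyloxy)furan
Product: 15 (5S)-5-[(1S,2Z,4S)-4-(TBSO)-1-hydroxy-7-methyl-3-(trimethylsilylmethyl)octa-2,6-dien-1-yl]-4-methylfuran-2(5H)-one, via O-trimethylsilyl ether of the aldol adduct 14 (not isolated)
Conditions: Ti(OiPr)4 (20 mol %), (R)-BINOL (20 mol %), Et2O, −20 °C; then MeOH, citric acid, 0 °C
Reagents that add atoms: 4-methyl-2-(trimethylsilyloxy)furan (13), Cc1coc(O[Si](C)(C)C)c1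
Why: Catalytic asymmetric vinylogous Mukaiyama aldol reaction: the furan attacks through its free position next to oxygen, the open transition state usual for Lewis-acid additions of 2-silyloxyfurans should favour the 5,1'-threo adduct, and the titanium BINOLate selects the aldehyde face, which together set both carbinol centres as (5S,1'S).

Step 10
Reactants: 15 (5S)-5-[(1S,2Z,4S)-4-(TBSO)-1-hydroxy-7-methyl-3-(trimethylsilylmethyl)octa-2,6-dien-1-yl]-4-methylfuran-2(5H)-one
Product: 16 (5S)-5-[(1S,2Z,4S)-1,4-bis(TBSO)-7-methyl-3-(trimethylsilylmethyl)octa-2,6-dien-1-yl]-4-methylfuran-2(5H)-one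
Conditions: TBSOTf, 2,6-lutidine, CH2Cl2, −78 °C
Reagents that add atoms: tert-butyldimethylsilyl trifluoromethanesulfonate, CC(C)(C)[Si](C)(C)OS(=O)(=O)C(F)(F)F
Why: Silylation of the secondary alcohol with the silyl triflate at low temperature should outrun γ-deprotonation of the butenolide.

Step 11
Reactants: 16 (5S)-5-[(1S,2Z,4S)-1,4-bis(TBSO)-7-methyl-3-(trimethylsilylmethyl)octa-2,6-dien-1-yl]-4-methylfuran-2(5H)-one
Product: 17 (2Z,4S,5S,6Z,8S)-5,8-bis(TBSO)-3,11-dimethyl-7-(trimethylsilylmethyl)dodeca-2,6,10-triene-1,4-diol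
Conditions: i-Bu2AlH (4 equiv), CH2Cl2, −78 → 0 °C; neutral aqueous work-up
Reagents that add atoms: none
Why: Reduction of the butenolide with i-Bu2AlH should go through the lactol to the ene-1,4-diol, whose Z trisubstituted alkene is inherited from the ring.

Step 12
Reactants: 17 (2Z,4S,5S,6Z,8S)-5,8-bis(TBSO)-3,11-dimethyl-7-(trimethylsilylmethyl)dodeca-2,6,10-triene-1,4-diol
Product: 18 (2S)-2-[(1S,2Z,4S)-1,4-bis(TBSO)-7-methyl-3-(trimethylsilylmethyl)octa-2,6-dien-1-yl]-3-methyl-2,5-dihydrofuran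
Conditions: PPh3, diisopropyl azodicarboxylate, THF, 0 °C → rt
Reagents that add atoms: none
Why: Intramolecular Mitsunobu etherification: the primary allylic hydroxyl is activated and displaced 5-exo-tet by the secondary one, so the secondary carbinol keeps its configuration.

Step 13
Reactants: 18 (2S)-2-[(1S,2Z,4S)-1,4-bis(TBSO)-7-methyl-3-(trimethylsilylmethyl)octa-2,6-dien-1-yl]-3-methyl-2,5-dihydrofuran
Product: 20 (1S,5S,6S)-6-(TBSO)-5-[(3S)-3-(TBSO)-6-methylhepta-1,5-dien-2-yl]-2-methylcyclohex-2-en-1-ol, via trimethylsilyl ether of the cyclohexenol 19 (not isolated)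
Conditions: Me3SiOTf (0.2 equiv), 2,6-di-tert-butyl-4-methylpyridine (0.3 equiv), CH2Cl2, −78 → −40 °C; then MeOH, pyridinium p-toluenesulfonate (cat.), 0 °C
Reagents that add atoms: none
Why: Proposed new method: Me3SiOTf should silylate the ring oxygen and the allylic O–CH2 bond should ionise, because the 3-methyl group makes the Z-locked allyl cation tertiary at its far end and leaves the carbinol oxygen as a neutral Me3Si ether that cannot return; the tethered allylsilane then adds through its CH terminus to the cationic CH2, and the β-silyl cation loses Me3Si+, which regenerates Me3SiOTf and carries the chain. The closest known reaction type is the Lewis-acid cation–olefin cyclisation of an acyclic allylic cation initiator (from an allylic alcohol, ester or ether) onto an allylsilane terminator, itself the chemical copy of the bisabolyl cation closure; new is the use of a 2,5-dihydrofuran C–O bond as initiator. The cyclohexene closes 6-endo with respect to the allyl cation (its double bond stays in the ring) and exo with respect to the allylsilane (its double bond becomes the exocyclic methylene). The one new stereocentre is controlled by the neighbouring OTBS carbinol: A(1,3) strain against the cis CH2SiMe3 group holds the carbinol hydrogen in the alkene plane, so the cation arm reaches the alkene face opposite to OTBS through a chair with OSiMe3, OTBS and the alkenyl group all equatorial, which should give the all-trans arrangement; the E/Z geometry of the allylsilane is erased in the product. The step needs ionisation of the O–CH2 and not the O–CH bond, C–C closure faster than a 1,2-hydride shift or proton loss from the cation, and no protodesilylation; these rest on the tertiary cation terminus, on the two-atom tether that allows only the six-membered closure (the alternative is a cyclobutane), on the low temperature and on the hindered pyridine base that removes traces of TfOH. Mild acidic methanolysis then frees the allylic alcohol and should leave both TBS ethers in place.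

Step 14
Reactants: 20 (1S,5S,6S)-6-(TBSO)-5-[(3S)-3-(TBSO)-6-methylhepta-1,5-dien-2-yl]-2-methylcyclohex-2-en-1-ol
Product: 21 (1R,2R,3S,4S,6S)-3-(TBSO)-4-[(3S)-3-(TBSO)-6-methylhepta-1,5-dien-2-yl]-1-methyl-7-oxabicyclo[4.1.0]heptan-2-ol
Conditions: VO(acac)2 (5 mol %), t-BuOOH (1.2 equiv), CH2Cl2, 0 °C → rt
Reagents that add atoms: tert-butyl hydroperoxide, CC(C)(C)OO
Why: Hydroxyl-directed epoxidation with VO(acac)2/t-BuOOH delivers oxygen to the allylic alkene on the face of the hydroxyl (hence cis to the side chain and trans to OTBS), which sets both oxirane centres, and should leave the two unfunctionalised alkenes alone.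

Step 15
Reactants: 21 (1R,2R,3S,4S,6S)-3-(TBSO)-4-[(3S)-3-(TBSO)-6-methylhepta-1,5-dien-2-yl]-1-methyl-7-oxabicyclo[4.1.0]heptan-2-ol
Product: 22 (1S,3S,4S,6S)-3-(TBSO)-4-[(3S)-3-(TBSO)-6-methylhepta-1,5-dien-2-yl]-1-methyl-7-oxabicyclo[4.1.0]heptan-2-one
Conditions: Dess–Martin periodinane, pyridine, CH2Cl2, 0 °C → rt
Reagents that add atoms: none
Why: Dess–Martin oxidation converts the directing alcohol into the ketone under buffered, non-epimerising conditions that the epoxide and silyl ethers should tolerate.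

Step 16
Reactants: 22 (1S,3S,4S,6S)-3-(TBSO)-4-[(3S)-3-(TBSO)-6-methylhepta-1,5-dien-2-yl]-1-methyl-7-oxabicyclo[4.1.0]heptan-2-one
Product: 23 (1S,3S,4S,6S)-3-hydroxy-4-[(3S)-3-hydroxy-6-methylhepta-1,5-dien-2-yl]-1-methyl-7-oxabicyclo[4.1.0]heptan-2-one
Conditions: HF·pyridine, pyridine, THF, 0 °C → rt
Reagents that add atoms: none
Why: Fluoride-mediated desilylation with pyridine-buffered HF should remove both TBS groups without opening the epoxy ketone.

Step 17
Reactants: 23 (1S,3S,4S,6S)-3-hydroxy-4-[(3S)-3-hydroxy-6-methylhepta-1,5-dien-2-yl]-1-methyl-7-oxabicyclo[4.1.0]heptan-2-one; 24 (2Z)-2-methylbut-2-enoic acid (angelic acid)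
Product: 25 CNP0271744.2 = (1S,3S,4S,6S)-1-methyl-4-[(3S)-6-methyl-3-{[(2Z)-2-methylbut-2-enoyl]oxy}hepta-1,5-dien-2-yl]-2-oxo-7-oxabicyclo[4.1.0]heptan-3-yl (2Z)-2-methylbut-2-enoate
Conditions: 24 (4 equiv), 2,4,6-trichlorobenzoyl chloride, Et3N, toluene, rt; then 23, 75 °C
Reagents that add atoms: (2Z)-2-methylbut-2-enoic acid (24), C/C=C(/C)C(=O)O
Why: Yamaguchi-type esterification through the mixed anhydride, run without a nucleophilic amine catalyst, should acylate both secondary hydroxyls while avoiding Z to E isomerisation of the angelate to the tiglate.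

Compound list
1 | methyl (2S)-oxirane-2-carboxylate (methyl (S)-glycidate) | COC(=O)[C@@H]1CO1 | starting material
2 | 2-methylprop-1-enylmagnesium bromide | CC(C)=C[Mg]Br | starting material
3 | methyl (2S)-2-hydroxy-5-methylhex-4-enoate | COC(=O)[C@H](CC=C(C)C)O | intermediate
4 | methyl (2S)-2-(TBSO)-5-methylhex-4-enoate | COC(=O)[C@H](CC=C(C)C)O[Si](C)(C)C(C)(C)C | intermediate
5 | tert-butyl acetate | CC(=O)OC(C)(C)C | starting material
6 | tert-butyl (4S)-4-(TBSO)-7-methyl-3-oxooct-6-enoate | CC(C)(C)OC(=O)CC(=O)[C@H](CC=C(C)C)O[Si](C)(C)C(C)(C)C | intermediate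
7 | tert-butyl (2Z,4S)-4-(TBSO)-7-methyl-3-(trifluoromethylsulfonyloxy)octa-2,6-dienoate | CC(C)(C)OC(=O)/C=C(\OS(=O)(=O)C(F)(F)F)[C@H](CC=C(C)C)O[Si](C)(C)C(C)(C)C | intermediate
8 | (trimethylsilyl)methylmagnesium chloride | C[Si](C)(C)C[Mg]Cl | starting material
9 | tert-butyl (2Z,4S)-4-(TBSO)-7-methyl-3-(trimethylsilylmethyl)octa-2,6-dienoate | CC(C)(C)OC(=O)/C=C(\C[Si](C)(C)C)[C@H](CC=C(C)C)O[Si](C)(C)C(C)(C)C | intermediate
10 | (2Z,4S)-4-(TBSO)-7-methyl-3-(trimethylsilylmethyl)octa-2,6-dien-1-ol | OC/C=C(\C[Si](C)(C)C)[C@H](CC=C(C)C)O[Si](C)(C)C(C)(C)C | intermediate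
11 | (2Z,4S)-4-(TBSO)-7-methyl-3-(trimethylsilylmethyl)octa-2,6-dienal | O=C/C=C(\C[Si](C)(C)C)[C@H](CC=C(C)C)O[Si](C)(C)C(C)(C)C | intermediate
12 | 4-methylfuran-2(5H)-one | CC1=CC(=O)OC1 | starting material
13 | 4-methyl-2-(trimethylsilyloxy)furan | Cc1coc(O[Si](C)(C)C)c1 | intermediate
14 | 1'-O-trimethylsilyl ether of 15 (not isolated) | C[Si](C)(C)C/C(=C\[C@H](O[Si](C)(C)C)[C@H]1OC(=O)C=C1C)[C@H](CC=C(C)C)O[Si](C)(C)C(C)(C)C | intermediate
15 | (5S)-5-[(1S,2Z,4S)-4-(TBSO)-1-hydroxy-7-methyl-3-(trimethylsilylmethyl)octa-2,6-dien-1-yl]-4-methylfuran-2(5H)-one | C[Si](C)(C)C/C(=C\[C@H](O)[C@H]1OC(=O)C=C1C)[C@H](CC=C(C)C)O[Si](C)(C)C(C)(C)C | intermediate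
16 | (5S)-5-[(1S,2Z,4S)-1,4-bis(TBSO)-7-methyl-3-(trimethylsilylmethyl)octa-2,6-dien-1-yl]-4-methylfuran-2(5H)-one | C[Si](C)(C)C/C(=C\[C@H](O[Si](C)(C)C(C)(C)C)[C@H]1OC(=O)C=C1C)[C@H](CC=C(C)C)O[Si](C)(C)C(C)(C)C | intermediate
17 | (2Z,4S,5S,6Z,8S)-5,8-bis(TBSO)-3,11-dimethyl-7-(trimethylsilylmethyl)dodeca-2,6,10-triene-1,4-diol | C[Si](C)(C)C/C(=C\[C@H](O[Si](C)(C)C(C)(C)C)[C@@H](O)/C(C)=C\CO)[C@H](CC=C(C)C)O[Si](C)(C)C(C)(C)C | intermediate
18 | (2S)-2-[(1S,2Z,4S)-1,4-bis(TBSO)-7-methyl-3-(trimethylsilylmethyl)octa-2,6-dien-1-yl]-3-methyl-2,5-dihydrofuran | C[Si](C)(C)C/C(=C\[C@H](O[Si](C)(C)C(C)(C)C)[C@H]1OCC=C1C)[C@H](CC=C(C)C)O[Si](C)(C)C(C)(C)C | intermediate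
19 | trimethylsilyl ether of 20 (not isolated) | C=C([C@H](CC=C(C)C)O[Si](C)(C)C(C)(C)C)[C@@H]1CC=C(C)[C@H](O[Si](C)(C)C)[C@H]1O[Si](C)(C)C(C)(C)C | intermediate
20 | (1S,5S,6S)-6-(TBSO)-5-[(3S)-3-(TBSO)-6-methylhepta-1,5-dien-2-yl]-2-methylcyclohex-2-en-1-ol | C=C([C@H](CC=C(C)C)O[Si](C)(C)C(C)(C)C)[C@@H]1CC=C(C)[C@H](O)[C@H]1O[Si](C)(C)C(C)(C)C | intermediate
21 | (1R,2R,3S,4S,6S)-3-(TBSO)-4-[(3S)-3-(TBSO)-6-methylhepta-1,5-dien-2-yl]-1-methyl-7-oxabicyclo[4.1.0]heptan-2-ol | C=C([C@H](CC=C(C)C)O[Si](C)(C)C(C)(C)C)[C@@H]1C[C@@H]2O[C@]2(C)[C@H](O)[C@H]1O[Si](C)(C)C(C)(C)C | intermediate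
22 | (1S,3S,4S,6S)-3-(TBSO)-4-[(3S)-3-(TBSO)-6-methylhepta-1,5-dien-2-yl]-1-methyl-7-oxabicyclo[4.1.0]heptan-2-one | C=C([C@H](CC=C(C)C)O[Si](C)(C)C(C)(C)C)[C@@H]1C[C@@H]2O[C@]2(C)C(=O)[C@H]1O[Si](C)(C)C(C)(C)C | intermediate
23 | (1S,3S,4S,6S)-3-hydroxy-4-[(3S)-3-hydroxy-6-methylhepta-1,5-dien-2-yl]-1-methyl-7-oxabicyclo[4.1.0]heptan-2-one | C=C([C@H](CC=C(C)C)O)[C@@H]1C[C@@H]2O[C@]2(C)C(=O)[C@H]1O | intermediate
24 | (2Z)-2-methylbut-2-enoic acid (angelic acid) | C/C=C(/C)C(=O)O | starting material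
25 | CNP0271744.2, (1S,3S,4S,6S)-1-methyl-4-[(3S)-6-methyl-3-{[(2Z)-2-methylbut-2-enoyl]oxy}hepta-1,5-dien-2-yl]-2-oxo-7-oxabicyclo[4.1.0]heptan-3-yl (2Z)-2-methylbut-2-enoate | C=C([C@H](CC=C(C)C)OC(=O)/C(C)=C\C)[C@@H]1C[C@@H]2O[C@]2(C)C(=O)[C@H]1OC(=O)/C(C)=C\C | target

Total step count: 17.
Longest linear sequence: 16 steps (steps 1–7 and 9–17); step 8 is a one-step side branch.

Steps most likely to fail

1. Step 13 (proposed new method). The dihydrofuran may not ionise under catalytic silyl triflate, or it may ionise and only return. The allyl cation may undergo a 1,2-hydride shift from the neighbouring carbinol carbon or lose a proton faster than it is captured. Traces of acid may protodesilylate the allylsilane, and facial selectivity at the new stereocentre may be poor. Fallback with known chemistry, setting out from diol 17 and coming back at cyclohexenol 20: the primary allylic hydroxyl of 17 is acetylated selectively (AcCl, 2,4,6-collidine, CH2Cl2, −78 °C) to the monoacetate F1, and the secondary hydroxyl is capped (Et3SiOTf, 2,6-lutidine) to give the triethylsilyl ether F2. F2 is then cyclised with BF3·OEt2 or catalytic Me3SiOTf in CH2Cl2 at −78 °C to the cyclised triethylsilyl ether F3. This is the established Lewis-acid cation–olefin cyclisation of an acyclic Z-allylic ester initiator onto an allylsilane terminator; here the allylsilane can assist departure of the acetate from the rear, which the dihydrofuran cannot offer. Methanolysis (pyridinium p-toluenesulfonate, MeOH) of F3 gives 20.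

2. Step 9. Enantioface selection and threo/erythro control may be insufficient with this hindered β,β-disubstituted enal, and the γ-silyl enal may suffer Lewis-acid-induced desilylation. Fallback, setting out from enal 11 and coming back at butenolide 16: an Evans syn-aldol reaction of 11 with the n-Bu2BOTf/Et3N enolate of (4R)-4-benzyl-3-{[(4-methoxybenzyl)oxy]acetyl}-1,3-oxazolidin-2-one gives the syn adduct F4, with the auxiliary controlling both carbinol centres. Transamidation (MeONHMe·HCl, AlMe3) gives the N-methoxy-N-methyl amide F5, silylation (TBSOTf, 2,6-lutidine) the silyl ether F6, and MeMgBr the methyl ketone F7. Buffered 2,3-dichloro-5,6-dicyano-1,4-benzoquinone in CH2Cl2/H2O removes the 4-methoxybenzyl group to give the α-hydroxy ketone F8. Ketenylidene(triphenyl)phosphorane (Ph3P=C=C=O, toluene, 80 °C) then closes the butenolide by O-acylation and intramolecular Wittig reaction to give 16.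

3. Step 17. The activated angelate may isomerise to the tiglate, acylation of the hindered α-ketol hydroxyl may stall, and warm amine base may cause ketol shift or epimerisation next to the ketone. Fallback, setting out from diol 23 and ending at 25: both hydroxyls are esterified with 2-[bis(2,2,2-trifluoroethoxy)phosphoryl]propanoic acid (EDC·HCl, DMAP cat., CH2Cl2, 0 °C) to the bis(phosphonate) F9. A twofold Still–Gennari olefination with acetaldehyde (KN(SiMe3)2, 18-crown-6, THF, −78 °C) then builds both (Z)-2-methylbut-2-enoates in place.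

Further compounds
F1 | step 13 | (2Z,4S,5S,6Z,8S)-5,8-bis(TBSO)-4-hydroxy-3,11-dimethyl-7-(trimethylsilylmethyl)dodeca-2,6,10-trien-1-yl acetate | C[Si](C)(C)C/C(=C\[C@H](O[Si](C)(C)C(C)(C)C)[C@@H](O)/C(C)=C\COC(C)=O)[C@H](CC=C(C)C)O[Si](C)(C)C(C)(C)C
F2 | step 13 | 4-O-triethylsilyl ether of F1 | C[Si](C)(C)C/C(=C\[C@H](O[Si](C)(C)C(C)(C)C)[C@@H](O[Si](CC)(CC)CC)/C(C)=C\COC(C)=O)[C@H](CC=C(C)C)O[Si](C)(C)C(C)(C)C
F3 | step 13 | triethylsilyl ether of cyclohexenol 20 | C=C([C@H](CC=C(C)C)O[Si](C)(C)C(C)(C)C)[C@@H]1CC=C(C)[C@H](O[Si](CC)(CC)CC)[C@H]1O[Si](C)(C)C(C)(C)C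
F4 | step 9 | (4R)-4-benzyl-3-[(2R,3S,4Z,6S)-6-(TBSO)-3-hydroxy-2-(4-methoxybenzyloxy)-9-methyl-5-(trimethylsilylmethyl)deca-4,8-dienoyl]-1,3-oxazolidin-2-one | COc1ccc(CO[C@@H](C(=O)N2[C@H](Cc3ccccc3)COC2=O)[C@@H](O)/C=C(\C[Si](C)(C)C)[C@H](CC=C(C)C)O[Si](C)(C)C(C)(C)C)cc1
F5 | step 9 | (2R,3S,4Z,6S)-6-(TBSO)-3-hydroxy-N-methoxy-2-(4-methoxybenzyloxy)-N,9-dimethyl-5-(trimethylsilylmethyl)deca-4,8-dienamide | COc1ccc(CO[C@@H](C(=O)N(C)OC)[C@@H](O)/C=C(\C[Si](C)(C)C)[C@H](CC=C(C)C)O[Si](C)(C)C(C)(C)C)cc1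
F6 | step 9 | 3-O-TBS ether of F5 | COc1ccc(CO[C@@H](C(=O)N(C)OC)[C@@H](O[Si](C)(C)C(C)(C)C)/C=C(\C[Si](C)(C)C)[C@H](CC=C(C)C)O[Si](C)(C)C(C)(C)C)cc1
F7 | step 9 | (3R,4S,5Z,7S)-4,7-bis(TBSO)-3-(4-methoxybenzyloxy)-10-methyl-6-(trimethylsilylmethyl)undeca-5,9-dien-2-one | COc1ccc(CO[C@@H](C(C)=O)[C@@H](O[Si](C)(C)C(C)(C)C)/C=C(\C[Si](C)(C)C)[C@H](CC=C(C)C)O[Si](C)(C)C(C)(C)C)cc1
F8 | step 9 | (3R,4S,5Z,7S)-4,7-bis(TBSO)-3-hydroxy-10-methyl-6-(trimethylsilylmethyl)undeca-5,9-dien-2-one | CC(=O)[C@H](O)[C@@H](O[Si](C)(C)C(C)(C)C)/C=C(\C[Si](C)(C)C)[C@H](CC=C(C)C)O[Si](C)(C)C(C)(C)C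
F9 | step 17 | bis{2-[bis(2,2,2-trifluoroethoxy)phosphoryl]propanoate} of diol 23 (phosphonate α-carbons as mixtures) | C=C([C@H](CC=C(C)C)OC(=O)C(C)P(=O)(OCC(F)(F)F)OCC(F)(F)F)[C@@H]1C[C@@H]2O[C@]2(C)C(=O)[C@H]1OC(=O)C(C)P(=O)(OCC(F)(F)F)OCC(F)(F)F
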